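In teal, dissolved substrate turns into target at 0.0248 s⁻¹ of itself over the first 15.0 s, but at 0.00905 s⁻¹ from there to 40.0 s. That is 2.74 times slower, although dissolved substrate is rising. What fades? Target needs partner, so I read this ratio as partner fading, with 0.5 percentage points of scatter on each reading.

the same everywhere: solid substrate 10 mM
- teal: partner 0.90 equiv; protic impurity 2 mM; the very flask that is asked about, followed so far
- flask: partner 0.900 equiv; protic impurity 2.00 mM; time 3.0 min

teal run (percent of the solid substrate charged)

| time / s | target / % | dissolved substrate / % |
|---|---|---|
| 10.0 | 0.8 | 9.0 |
| 15.0 | 2.1 | 11.3 |
| 40.0 | 5.8 | 21.4 |

(scatter of a reading: 0.5 percentage points)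

- solid, in amounts per volume of the solution: solid substrate
- at the start none of the solid substrate is in solution
- dissolved substrate means what is dissolved; the solid is not counted in it

- cedar: doubling the solubility of the solid substrate, all else as stated
- elm: doubling the amount of partner, all else as stated
- alder: doubling the dissolution coefficient of the solid substrate, all else as stated

- amount of target at 3.0 min, in percent of the solid substrate charged
- concentration of dissolved substrate in solution at 20 s, in percent of saturation
- the change that raises the amount of target at 3.0 min, in percent of the solid substrate charged most ("none" if none brings more than 2 percentage points) (cedar / elm / alder / none)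
- amount of target at 3.0 min, in percent of the solid substrate charged, after cedar

How fast does it fade? The middles of the two windows lie 20.0 s apart, so the fading constant reads 0.0504 s⁻¹. That is a half-life of 13.8 s, far shorter than the 3.0 min asked about.

How much target is still to come? I divide the last target rate by the fading constant, and time drops out. I take that last rate as the rate at the last reading, which is rough. So I commit to 8.74% in teal: this is the partner harvest, the last target reading plus the last target rate over the fading constant. With dissolved substrate and the fading constant held level, it scales with the equivalents of partner, so I expect elm to pay.

The forecast gives 36%, 41%, elm and 55%, with the “rate falling as partner is used”. Its amount of target is higher than mine.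

The flask gives 11.4%, 46.1%, elm and 17.8%.

    solid substrate + protic impurity → quenched substrate (k = 16.0 M⁻¹ s⁻¹)
    partner → decomposed reagent (k = 0.0300 s⁻¹)
    dissolved substrate + partner → target (k = 3.30 M⁻¹ s⁻¹)
    solid substrate ⇌ dissolved substrate, rate k4*(cs4 - [dissolved substrate]) while solid is left; crystals form when [dissolved substrate] > cs4 (solubility = 3.10 mM, k = 0.0380 s⁻¹)
    partner ⇌ dormant form (K = 0.550, k = 0.0110 s⁻¹)
    dissolved substrate + target → side product (k = 0.200 M⁻¹ s⁻¹)

In this flask at 0.340 min, partner has a half-life of 0.39 min by decomposition to decomposed reagent, shorter than the 2.4 min by reaction to target. Free partner, the limiting reagent, stands at 1.3% of its charge at 3.00 min, with a further 0.217 mM as dormant form, and the target of 11.4% stands 2.7 points above the harvest of 8.74%.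

With 2.20 equiv of partner, the harvest scaled by equivalents gives 21.4%. That flask gives 25.0%.

(The readings were computed with made-up constants; noise was put on by code.)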